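A direct plan would buy the whole flavonol skeleton as quercetin A1 and only sort its five hydroxyls: 7-O-methylation of A1, with the ring B catechol masked in passing as a cyclic arylboronate, would give rhamnetin A2, 4'-O-benzylation would give 4'-O-benzylrhamnetin A3, sulfation of O-3 and O-3' would give the 4'-O-benzyl-protected dipotassium 3,3'-disulfate A4, and hydrogenolysis with cold protonation would give the target.
It would form no ring, no C-C bond and no stereocentre, so nothing would be left to chance in a closure, but every step would be spent on site selection with no gain in skeletal complexity.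
Its weakest steps would be:
(a) the boronate-masked 7-O-methylation of A1, an untested one-pot in which carbonate could open the boronate and small acidity gaps between 7-OH, 4'-OH and 3-OH would decide the site, giving regioisomers of A2 that are hard to separate and to assign;
(b) the 4'-O-monobenzylation of A2, again ruled only by acidity among 4'-OH, 3-OH and 3'-OH, where a misplaced benzyl group in A3 would pass unnoticed into a misplaced sulfate;
(c) the double sulfation of A3 to A4 on the last and most precious material, which would have to drive the hydrogen-bonded 3-OH to completion yet spare the free 5-OH.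

Plan of the new route
The retrosynthesis first cuts the two S-O bonds (O-3, O-3') back to a diol with no other free hydroxyl, then opens ring C at O1-C2, C2-C3 and C3-O: ring A enters as an aryl methyl ketone (C4, C3), ring B as an aldehyde (C2), and the 3-oxygen comes from H2O2.
Rings A and B are bought and ring C is made last, in one operation that copies the biosynthetic order chalcone → flavanone → dihydroflavonol → flavonol.
The enabling feature is ring C, a 3-hydroxy-4-pyranone whose C2-C3-C4 are the enone carbons of a chalcone and whose O1 is a phenol oxygen ortho to the acyl-bearing C4a. C4a lies on a local mirror plane of ring A (through C4a and C7-OMe) between O1 and O-5, so ring A derives from a symmetric 2,6-dihydroxy-4-methoxyphenyl ketone that cannot be monobenzylated at a wrong oxygen.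
The ring B hydroxyl that becomes O-3' is meta to the enone and can stay free, so the key step leaves exactly two free hydroxyls, O-3 and O-3'. No polyphenol is alkylated site-selectively, 7-OMe, 5-O and 4'-O arrive fixed in the building blocks, and the sulfation is exhaustive instead of selective.

Key step: step 2

Assumption: the target is taken as the free bis(hydrogen sulfate) as drawn; being a strong acid prone to acid-catalysed hydrolysis, it is liberated cold in the last operation and freeze-dried at once.

Step 1
Reactants: 1 2',6'-dihydroxy-4'-methoxyacetophenone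
Product: 2 2'-(benzyloxy)-6'-hydroxy-4'-methoxyacetophenone
Conditions: BnBr (1.05 eq), K2CO3 (1.2 eq), acetone, reflux, 8 h
Reagents that add atoms: benzyl bromide BrCc1ccccc1
Why: Williamson etherification of a symmetric diol whose two hydroxyls are equivalent, so only one mono-ether can form, and the remaining hydroxyl is then locked in a hydrogen bond to the acetyl carbonyl and is alkylated far more slowly, as in the mono-O-benzylation of 2',6'-dihydroxyacetophenones.

Step 2
Reactants: 2 2'-(benzyloxy)-6'-hydroxy-4'-methoxyacetophenone; 3 4-(benzyloxy)-3-hydroxybenzaldehyde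
Product: 6 4',5-di-O-benzylrhamnetin, via chalcone 4 (not isolated), via trans-dihydroflavonol 5 (not isolated)
Conditions: KOH (50% aq, 10 eq), EtOH, 25 °C, 48 h; then MeOH, 0 °C, 30% H2O2 (6 eq), 0 → 20 °C, 6 h; 1 M HCl to pH 4
Reagents that add atoms: hydrogen peroxide OO
Why: The potassium enolate of 2 adds to aldehyde 3 and the aldol loses hydroxide (Claisen-Schmidt condensation) to give the (E)-chalcone 4 as its diphenoxide; on addition of H2O2 the free ortho phenoxide of ring A closes ring C by 6-endo-trig oxa-Michael addition at the β-carbon (O1-C2), the resulting enolate is hydroxylated at C3 by H2O2 to the trans-dihydroflavonol 5, and alkaline peroxide dehydrogenates C2-C3 to the flavonol 6 (Algar-Flynn-Oyamada reaction). The closest known reaction type is the one-pot Claisen-Schmidt/Algar-Flynn-Oyamada preparation of 5,7-dialkoxyflavonols from 2'-hydroxy-4',6'-dialkoxyacetophenones and alkoxy- or meta-hydroxybenzaldehydes. Ring C is the only ring closed, through the phenoxide oxygen onto the benzylic β-carbon; the two stereocentres of 5 (C2 and C3, trans with aryl and hydroxyl equatorial) are transient and vanish on dehydrogenation, so no configuration has to be controlled. The selectivity needed is six-membered flavonol over five-membered aurone (attack at the α-carbon, the known diversion of 6'-alkoxychalcones); it should be secured by the para benzyloxy group of ring B, which stabilises positive character at the β-carbon, by the low temperature, and by the ring B phenoxide being meta to the enone, so that it does not quench the electrophilicity of the β-carbon. Chemoselectivity follows from the substrate: the only oxygen nucleophile that can reach the enone is the one free ortho phenoxide, since the other ortho oxygen of ring A is a benzyl ether, and the benzyl and methyl ethers are inert to cold alkaline H2O2.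

Step 3
Reactants: 6 4',5-di-O-benzylrhamnetin
Product: 7 4',5-di-O-benzyl-protected bis(tributylammonium) 3,3'-disulfate
Conditions: Bu3N·SO3 (6 eq), Bu3N (3 eq), MeCN-DMF 4:1, 70 °C, 12 h; SiO2 (CH2Cl2/MeOH)
Reagents that add atoms: tributylsulfoammonium betaine (Bu3N·SO3) CCCC[N+](CCCC)(CCCC)S(=O)(=O)[O-]
Why: O-sulfation by SO3 transfer from a trialkylamine-SO3 complex to the only two free hydroxyls, the 3-enol and the 3'-phenol, so that exhaustive conditions cannot place a sulfate elsewhere, while the lipophilic tributylammonium counter-ions should allow extraction and chromatography on silica.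

Step 4
Reactants: 7 4',5-di-O-benzyl-protected bis(tributylammonium) 3,3'-disulfate
Product: 9 target, via its bis(tributylammonium) form 8 (not isolated)
Conditions: H2 (1 atm), 10% Pd/C, MeOH, 25 °C, 4 h; filter; then sulfonic acid cation-exchange resin (H+ form), H2O-MeCN 9:1, 0 °C; lyophilise
Reagents that add atoms: none
Why: Catalytic hydrogenolysis cleaves the 4'- and 5-O-benzyl ethers (aryl sulfate monoester anions and the chromone C2=C3 bond are inert to H2 over palladium on carbon at 1 atm), and cold cation exchange replaces tributylammonium by protons to give the bis(hydrogen sulfate) without mineral acid or heat.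

Compound list
1 | 2',6'-dihydroxy-4'-methoxyacetophenone (1-(2,6-dihydroxy-4-methoxyphenyl)ethan-1-one) | CC(=O)c1c(O)cc(OC)cc1O | starting material
2 | 2'-(benzyloxy)-6'-hydroxy-4'-methoxyacetophenone (1-[2-(benzyloxy)-6-hydroxy-4-methoxyphenyl]ethan-1-one) | CC(=O)c1c(O)cc(OC)cc1OCc1ccccc1 | intermediate
3 | 4-(benzyloxy)-3-hydroxybenzaldehyde | O=Cc1ccc(OCc2ccccc2)c(O)c1 | starting material
4 | (E)-1-[2-(benzyloxy)-6-hydroxy-4-methoxyphenyl]-3-[4-(benzyloxy)-3-hydroxyphenyl]prop-2-en-1-one (chalcone) | COc1cc(O)c(C(=O)/C=C/c2ccc(OCc3ccccc3)c(O)c2)c(OCc2ccccc2)c1 | intermediate (not isolated)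
5 | (±)-trans-5-(benzyloxy)-2-[4-(benzyloxy)-3-hydroxyphenyl]-3-hydroxy-7-methoxy-2,3-dihydro-4H-chromen-4-one (racemic; the 2R,3R enantiomer is drawn) | C(c1ccccc1)Oc1ccc(cc1O)[C@@H]2[C@H](C(=O)c3c(OCc4ccccc4)cc(OC)cc3O2)O | intermediate (not isolated)
6 | 4',5-di-O-benzylrhamnetin (5-(benzyloxy)-2-[4-(benzyloxy)-3-hydroxyphenyl]-3-hydroxy-7-methoxy-4H-chromen-4-one) | COc1cc(OCc2ccccc2)c2c(=O)c(O)c(-c3ccc(OCc4ccccc4)c(O)c3)oc2c1 | intermediate
7 | 4',5-di-O-benzyl-protected bis(tributylammonium) 3,3'-disulfate (sulfate esters at O-3 of ring C and O-3' of ring B) | COc1cc(OCc2ccccc2)c2c(=O)c(OS(=O)(=O)[O-])c(-c3ccc(OCc4ccccc4)c(OS(=O)(=O)[O-])c3)oc2c1.CCCC[NH+](CCCC)CCCC.CCCC[NH+](CCCC)CCCC | intermediate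
8 | bis(tributylammonium) form of the target | COc1cc(O)c2c(=O)c(OS(=O)(=O)[O-])c(-c3ccc(O)c(OS(=O)(=O)[O-])c3)oc2c1.CCCC[NH+](CCCC)CCCC.CCCC[NH+](CCCC)CCCC | intermediate (not isolated)
9 | 5-hydroxy-2-[4-hydroxy-3-(sulfooxy)phenyl]-7-methoxy-4-oxo-4H-chromen-3-yl hydrogen sulfate | COc1cc(O)c2c(=O)c(OS(=O)(=O)O)c(-c3ccc(O)c(OS(=O)(=O)O)c3)oc2c1 | target

Total step count: 4. Longest linear sequence: 4 steps (1 → 2 → 6 → 7 → 9); aldehyde 3 enters in step 2.

Steps most likely to fail

Step 2. The condensation may stall because both partners are phenoxides, and the oxidative cyclisation may divert to the five-membered aurone by attack at the α-carbon. The fallback sets out from 2 and separates epoxidation from ring closure. The remaining hydroxyl is protected (NaH, MOMCl, DMF, 0 °C) to give 1-[2-(benzyloxy)-4-methoxy-6-(methoxymethoxy)phenyl]ethan-1-one F1. Condensation with 3 (KOH, EtOH, 25 °C) gives the isolated chalcone (E)-1-[2-(benzyloxy)-4-methoxy-6-(methoxymethoxy)phenyl]-3-[4-(benzyloxy)-3-hydroxyphenyl]prop-2-en-1-one F2. Weitz-Scheffer epoxidation (30% H2O2, 2 M NaOH, MeOH, 0 °C) gives the racemic trans-epoxide [2-(benzyloxy)-4-methoxy-6-(methoxymethoxy)phenyl]{3-[4-(benzyloxy)-3-hydroxyphenyl]oxiran-2-yl}methanone F3. HCl in MeOH-THF at 50 °C then removes the methoxymethyl group and the freed phenol opens the epoxide at the benzylic carbon, which is cation-stabilised by the para benzyloxy group, so that only the six-membered ring can form. The fallback comes back to the route at the dihydroflavonol 5, now isolated (a cis isomer would converge as well), which the alkaline H2O2 stage of step 2 dehydrogenates to 6.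

Step 3. Sulfation of the hydrogen-bonded 3-hydroxyl may stop at the 3'-monosulfate, or the enol sulfate may be lost on silica. The fallback sets out from 6 and uses a protected sulfate. 2,2,2-Trichloroethyl chlorosulfate with Et3N and DMAP in THF should give the neutral, chromatographable 4',5-di-O-benzyl-protected 3,3'-bis(2,2,2-trichloroethyl sulfate) F4. Zn and HCO2NH4 in MeOH remove both trichloroethyl groups by reductive fragmentation to give the 4',5-di-O-benzyl-protected diammonium 3,3'-disulfate F5. Hydrogenolysis (H2, 10% Pd/C, MeOH) gives the diammonium form F6 of the target, and cold proton exchange as in step 4 comes back to the route at 9.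

Step 4. The 3-sulfate may be hydrolysed while protons are exchanged on the strongly acidic resin and the acidic eluate is concentrated. The fallback sets out from 8 and liberates the acid by precipitation-driven metathesis instead. The filtered hydrogenolysis solution is passed at neutral pH through a cation-exchange resin in the Ba2+ form to give the barium form F7 of the target. Exactly one equivalent of cold 0.05 M H2SO4 is added, the insoluble sulfate is centrifuged off and the supernatant is freeze-dried, which comes back to the route at 9 without any excess of acid.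

Further compounds
F1 | step 2 | 1-[2-(benzyloxy)-4-methoxy-6-(methoxymethoxy)phenyl]ethan-1-one | CC(=O)c1c(OCOC)cc(OC)cc1OCc1ccccc1
F2 | step 2 | (E)-1-[2-(benzyloxy)-4-methoxy-6-(methoxymethoxy)phenyl]-3-[4-(benzyloxy)-3-hydroxyphenyl]prop-2-en-1-one | COCOc1cc(OC)cc(OCc2ccccc2)c1C(=O)/C=C/c1ccc(OCc2ccccc2)c(O)c1
F3 | step 2 | racemic trans-[2-(benzyloxy)-4-methoxy-6-(methoxymethoxy)phenyl]{3-[4-(benzyloxy)-3-hydroxyphenyl]oxiran-2-yl}methanone (one enantiomer drawn) | COCOc1cc(OC)cc(OCc2ccccc2)c1C(=O)[C@H]1O[C@@H]1c1ccc(OCc2ccccc2)c(O)c1
F4 | step 3 | 4',5-di-O-benzyl-protected 3,3'-bis(2,2,2-trichloroethyl sulfate) | COc1cc(OCc2ccccc2)c2c(=O)c(OS(=O)(=O)OCC(Cl)(Cl)Cl)c(-c3ccc(OCc4ccccc4)c(OS(=O)(=O)OCC(Cl)(Cl)Cl)c3)oc2c1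
F5 | step 3 | 4',5-di-O-benzyl-protected diammonium 3,3'-disulfate | COc1cc(OCc2ccccc2)c2c(=O)c(OS(=O)(=O)[O-])c(-c3ccc(OCc4ccccc4)c(OS(=O)(=O)[O-])c3)oc2c1.[NH4+].[NH4+]
F6 | step 3 | diammonium form of the target | COc1cc(O)c2c(=O)c(OS(=O)(=O)[O-])c(-c3ccc(O)c(OS(=O)(=O)[O-])c3)oc2c1.[NH4+].[NH4+]
F7 | step 4 | barium form of the target | COc1cc(O)c2c(=O)c(OS(=O)(=O)[O-])c(-c3ccc(O)c(OS(=O)(=O)[O-])c3)oc2c1.[Ba+2]
A1 | direct plan | quercetin | Oc1cc(O)c2c(=O)c(O)c(-c3ccc(O)c(O)c3)oc2c1
A2 | direct plan | rhamnetin (7-O-methylquercetin) | COc1cc(O)c2c(=O)c(O)c(-c3ccc(O)c(O)c3)oc2c1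
A3 | direct plan | 4'-O-benzylrhamnetin | COc1cc(O)c2c(=O)c(O)c(-c3ccc(OCc4ccccc4)c(O)c3)oc2c1
A4 | direct plan | 4'-O-benzyl-protected dipotassium 3,3'-disulfate | COc1cc(O)c2c(=O)c(OS(=O)(=O)[O-])c(-c3ccc(OCc4ccccc4)c(OS(=O)(=O)[O-])c3)oc2c1.[K+].[K+]
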